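## Retrosynthetic overview

1. Feature: C3 and C3' of the two pyrrole rings are bonded to each other. Each sits on a benzo carbon (C3a, C3a') whose ortho neighbour (C7a, C7a') bears N1 or N1'. The chain C3a–C3–C3'–C3a' is therefore the ethane bridge of a 2,2'-dinitrobibenzyl that lacks only the CH units C2 and C2'.
2. C2–Br and C2'–Br are removed first, by late electrophilic bromination of 5,5',6,6'-tetrabromo-3,3'-biindole with C3 and C3' blocked.
3. N1–C2 and N1'–C2' are cut next. Both pyrrole rings close in one reductive operation from a bis(dimethylamino)diene, and the two dibromobenzo rings are present from the start.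
4. Key disconnection C2–C3 and C2'–C3': twofold aminomethylenation of 1,2-bis(4,5-dibromo-2-nitrophenyl)ethane with tert-butoxybis(dimethylamino)methane.
5. C3–C3' is formed at the sp3 stage by oxidative dimerisation of 4,5-dibromo-2-nitrotoluene, which comes from nitration of 3,4-dibromotoluene.

Key step: step 3

Assumption: the target string carries no descriptor for the C3–C3' axis, so the hexabromide is made without control of axial configuration (racemic if the axis proves configurationally stable).

## Route

Step 1
Reactants: 1 3,4-dibromotoluene
Product: 2 4,5-dibromo-2-nitrotoluene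
Conditions: fuming HNO3, conc. H2SO4, 0 °C to rt; recrystallisation from EtOH
Reagents that add atoms: nitric acid, O[N+](=O)[O-]
Why: Electrophilic aromatic nitration, in which C6 of 1 is ortho to the activating methyl group and para to the C3 bromine, whereas C2 is squeezed between methyl and bromine and C5 is meta to methyl, so the 2-nitro-4,5-dibromo pattern should dominate and minor isomers should be removed by crystallisation.

Step 2
Reactants: 2 4,5-dibromo-2-nitrotoluene (two molecules)
Product: 4 1,2-bis(4,5-dibromo-2-nitrophenyl)ethane, via benzylic bromide 3 (not isolated)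
Conditions: KOtBu, THF, 0 °C, 2 min; then Br2, 0 °C, 5 min; ice-water quench
Reagents that add atoms: none
Why: Oxidative dimerisation of an ortho-nitrobenzyl anion, an established entry to 2,2'-dinitrobibenzyls including halogenated ones: tert-butoxide removes a methyl proton acidified by the ortho nitro group, bromine converts part of the anion into 3, and a second anion displaces its bromide, while the bulky base, the low temperature and the short contact time hold back substitution at the bromine para to nitro and over-oxidation to the stilbene.

Step 3
Reactants: 4 1,2-bis(4,5-dibromo-2-nitrophenyl)ethane, 5 tert-butoxybis(dimethylamino)methane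
Product: 7 (1E,3E)-2,3-bis(4,5-dibromo-2-nitrophenyl)-N,N,N',N'-tetramethylbuta-1,3-diene-1,4-diamine, via mono-enamine 6 (not isolated)
Conditions: 5 (large excess, added in portions), DMF, 120 °C, slow Ar sweep, 24–48 h
Reagents that add atoms: tert-butoxybis(dimethylamino)methane (5), CN(C)C(OC(C)(C)C)N(C)C
Why: Heat splits 5 into tert-butoxide and the tetramethylformamidinium ion; the alkoxide removes a benzylic proton of 4 (anion delocalised into the ortho nitro group, helped inductively by the para bromine), the carbanion adds to the formamidinium carbon, and loss of dimethylamine from the aminal gives 6 with the new C2–C3 bond. The CH2 left in 6 is still ortho-nitrobenzylic and now also allylic, so the same sequence at C3' forms C2'–C3' and gives 7. This is the enamine stage of the Leimgruber–Batcho indole synthesis, routine for methyl groups and known but slow at secondary benzylic carbons, while the twofold aminomethylenation of 1,2-diactivated ethanes such as succinic esters shows that two adjacent carbons can both be condensed; hence the most reactive formamide acetal equivalent, a large excess and long heating. No ring closes and no stereocentre arises; the E geometry drawn at both C=C bonds (nitrogen anti to its own aryl group) is the less crowded one and does not matter, since the later closure runs by addition–elimination at C2 and C2'. Site selectivity rests on the substrate, in which only the two symmetry-equivalent benzylic CH2 groups are acidic, and completion of the second condensation is driven by sweeping out dimethylamine and tert-butanol. The same sweep and the absence of any added secondary amine limit nucleophilic displacement of the bromines para to nitro, which are further protected once the anion or the enamine pushes electron density into the nitroarene.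

Step 4
Reactants: 7 (1E,3E)-2,3-bis(4,5-dibromo-2-nitrophenyl)-N,N,N',N'-tetramethylbuta-1,3-diene-1,4-diamine
Product: 9 5,5',6,6'-tetrabromo-1H,1'H-3,3'-biindole, via bis-aniline 8 (not isolated)
Conditions: Fe powder (excess), AcOH, toluene, 90 °C, Ar; filtration, aq. NaHCO3 wash
Reagents that add atoms: none
Why: Reductive stage of the Leimgruber–Batcho synthesis, in which iron in acetic acid reduces both nitro groups without touching the aryl bromides and each aniline nitrogen of 8 adds in a 5-exo-trig sense to its own C3-protonated enamine (iminium) carbon and expels dimethylamine, the fast and irreversible aromatisation to the pyrrole ring favouring this closure over the slower six-membered closure onto the enamine carbon of the other half.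

Step 5
Reactants: 9 5,5',6,6'-tetrabromo-1H,1'H-3,3'-biindole
Product: 10 2,2',5,5',6,6'-hexabromo-1H,1'H-3,3'-biindole (CNP0143195.0)
Conditions: NBS (2.05 equiv), THF, −78 to 0 °C, dark; aq. Na2S2O3/NaHCO3 quench
Reagents that add atoms: N-bromosuccinimide, O=C1CCC(=O)N1Br
Why: Electrophilic bromination of a 3-substituted indole with NBS, in which attack at the blocked C3 followed by bromine migration (or direct attack at C2) delivers the 2-bromoindole, while C4 and C7 are deactivated and shielded by the neighbouring bromines, so two equivalents should stop at the 2,2'-dibromide.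

## Compound list

1 | 3,4-dibromotoluene | Cc1ccc(Br)c(Br)c1 | starting material
2 | 4,5-dibromo-2-nitrotoluene | Cc1cc(Br)c(Br)cc1[N+](=O)[O-] | intermediate
3 | 4,5-dibromo-2-nitrobenzyl bromide | BrCc1cc(Br)c(Br)cc1[N+](=O)[O-] | intermediate
4 | 1,2-bis(4,5-dibromo-2-nitrophenyl)ethane | [O-][N+](=O)c1cc(Br)c(Br)cc1CCc1cc(Br)c(Br)cc1[N+](=O)[O-] | intermediate
5 | tert-butoxybis(dimethylamino)methane | CN(C)C(OC(C)(C)C)N(C)C | starting material
6 | (E)-2,3-bis(4,5-dibromo-2-nitrophenyl)-N,N-dimethylprop-1-en-1-amine | CN(C)/C=C(/c1cc(Br)c(Br)cc1[N+](=O)[O-])Cc1cc(Br)c(Br)cc1[N+](=O)[O-] | intermediate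
7 | (1E,3E)-2,3-bis(4,5-dibromo-2-nitrophenyl)-N,N,N',N'-tetramethylbuta-1,3-diene-1,4-diamine | CN(C)/C=C(/c1cc(Br)c(Br)cc1[N+](=O)[O-])\C(c1cc(Br)c(Br)cc1[N+](=O)[O-])=C/N(C)C | intermediate
8 | (1E,3E)-2,3-bis(2-amino-4,5-dibromophenyl)-N,N,N',N'-tetramethylbuta-1,3-diene-1,4-diamine | CN(C)/C=C(/c1cc(Br)c(Br)cc1N)\C(c1cc(Br)c(Br)cc1N)=C/N(C)C | intermediate
9 | 5,5',6,6'-tetrabromo-1H,1'H-3,3'-biindole | Brc1cc2[nH]cc(-c3c[nH]c4cc(Br)c(Br)cc34)c2cc1Br | intermediate
10 | 2,2',5,5',6,6'-hexabromo-1H,1'H-3,3'-biindole | Brc1cc2[nH]c(Br)c(-c3c(Br)[nH]c4cc(Br)c(Br)cc34)c2cc1Br | target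

## Step count and risks

Total step count: 5. Longest linear sequence: 5.

**Step 3.**
- What may go wrong: The condensation may stall after the first benzylic carbon has reacted. The second deprotonation takes place at a crowded carbon, and the twisted aryl groups weaken the push–pull stabilisation that normally pulls the equilibrium over. Prolonged heating also gives liberated dimethylamine time to displace the bromines para to nitro.
- Fallback, from 4 back to 9: The one-carbon unit is brought in at the alcohol level with the much smaller electrophile formaldehyde, a reaction known for ortho-nitroethylbenzene. Paraformaldehyde and catalytic benzyltrimethylammonium hydroxide in DMSO at about 70 °C should hydroxymethylate both benzylic carbons to 2,3-bis(4,5-dibromo-2-nitrophenyl)butane-1,4-diol F1. Its meso and racemic forms are both usable, because the two stereocentres vanish on aromatisation. Swern oxidation activates both hydroxyl groups before base is added and so avoids lactol formation; it should give 2,3-bis(4,5-dibromo-2-nitrophenyl)butanedial F2. The crude dialdehyde is treated with Fe powder in AcOH as in step 4. The 2,3-bis(2-amino-4,5-dibromophenyl)butanedial F3 formed in the flask should close twice with loss of water to 9.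

**Step 4.**
- What may go wrong: The first aniline meets two electrophilic carbons, so six-membered closure onto the enamine carbon of the other half may compete with the five-membered closure. Acid hydrolysis of the bis-enamine followed by Paal–Knorr-type cyclodehydration may outrun the reduction. The reduction may also stop at the N-hydroxy stage.
- Fallback, from 2 back to 9: Each pyrrole ring is closed on a monomer that holds only one nitrogen and one electrophilic carbon, and C3–C3' is formed afterwards. N,N-dimethylformamide dimethyl acetal in DMF at 110 °C should convert the methyl group of 2 into (E)-2-(4,5-dibromo-2-nitrophenyl)-N,N-dimethylethenamine F4. Fe powder in AcOH reduces it to 4,5-dibromo-2-[(E)-2-(dimethylamino)ethenyl]aniline F5, which closes in the flask to 5,6-dibromo-1H-indole F6. Oxidative C3–H/C3–H homocoupling with catalytic Pd(OCOCF3)2 and Cu(OAc)2 as terminal oxidant in DMSO at room temperature, a known dimerisation of free NH indoles, should then give 9. At that temperature, rapid reoxidation of zerovalent palladium should leave the C–Br bonds alone.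

**Step 5.**
- What may go wrong: The electron-rich biindole may be oxidised instead of substituted. Bromination may run on into the benzo rings or onto nitrogen. The second bromination may be sluggish once the first bromine has twisted the axis. The 2-bromoindole units may suffer acid-promoted hydrolysis during work-up.
- Fallback, from 9 back to 10: The electrophilic substitution is replaced by directed metalation. Boc2O and DMAP in THF should give di-tert-butyl 5,5',6,6'-tetrabromo-3,3'-biindole-1,1'-dicarboxylate F7. LDA in THF at −78 °C lithiates C2 and C2' under carbamate direction; this amide base is known to leave ring bromines of N-Boc-indoles untouched. A quench with 1,2-dibromo-1,1,2,2-tetrachloroethane should give di-tert-butyl 2,2',5,5',6,6'-hexabromo-3,3'-biindole-1,1'-dicarboxylate F8. Anhydrous TFA in CH2Cl2 at 0 °C then removes both carbamates to give 10.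

Further compounds
F1 | step 3 | 2,3-bis(4,5-dibromo-2-nitrophenyl)butane-1,4-diol (meso and racemic forms) | OCC(c1cc(Br)c(Br)cc1[N+](=O)[O-])C(CO)c1cc(Br)c(Br)cc1[N+](=O)[O-]
F2 | step 3 | 2,3-bis(4,5-dibromo-2-nitrophenyl)butanedial (meso and racemic forms) | O=CC(c1cc(Br)c(Br)cc1[N+](=O)[O-])C(C=O)c1cc(Br)c(Br)cc1[N+](=O)[O-]
F3 | step 3 | 2,3-bis(2-amino-4,5-dibromophenyl)butanedial (meso and racemic forms) | O=CC(c1cc(Br)c(Br)cc1N)C(C=O)c1cc(Br)c(Br)cc1N
F4 | step 4 | (E)-2-(4,5-dibromo-2-nitrophenyl)-N,N-dimethylethenamine | CN(C)/C=C/c1cc(Br)c(Br)cc1[N+](=O)[O-]
F5 | step 4 | 4,5-dibromo-2-[(E)-2-(dimethylamino)ethenyl]aniline | CN(C)/C=C/c1cc(Br)c(Br)cc1N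
F6 | step 4 | 5,6-dibromo-1H-indole | Brc1cc2cc[nH]c2cc1Br
F7 | step 5 | di-tert-butyl 5,5',6,6'-tetrabromo-3,3'-biindole-1,1'-dicarboxylate | CC(C)(C)OC(=O)n1cc(-c2cn(C(=O)OC(C)(C)C)c3cc(Br)c(Br)cc23)c2cc(Br)c(Br)cc21
F8 | step 5 | di-tert-butyl 2,2',5,5',6,6'-hexabromo-3,3'-biindole-1,1'-dicarboxylate | CC(C)(C)OC(=O)n1c(Br)c(-c2c(Br)n(C(=O)OC(C)(C)C)c3cc(Br)c(Br)cc23)c2cc(Br)c(Br)cc21
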